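# Plakortolide Q (20): synthesis design

## The problem

Plakortolide Q (20) is a 1,2-dioxane that shares its C3–C4 bond with a γ-butyrolactone in a cis fusion. C6 carries a methyl group and a ten-carbon chain ending in an (E,E)-1-phenylbutadiene. Plakortolide numbering is used in the text: C1 is the lactone carbonyl, C3 and C6 are the two peroxy carbons, the chain is C7–C16; in the systematic names C3, C4 and C6 appear as C7a, C4a and C3. Three stereocentres have to be set, C3 (R), C4 (R) and C6 (S), two of them quaternary. C3 and C4 are adjacent and a small ring can enforce their relationship, whereas C6 lies 1,3 to C4 across the dioxane and can only be reached through the conformation of the finished bicycle. C4 is therefore fixed first in the absolute sense and should then control C3 through the ring fusion and C6 through 1,3-induction. Once the O–O bond is present, hydrogenation, phosphines and low-valent metals are excluded, and because the C3–O bond is β to the lactone carbonyl, any base that enolises C2 opens the dioxane by E1cB elimination. The styryl diene would not survive diimide or radical oxygenation, so it has to be attached last and under conditions the peroxy lactone tolerates. The peroxide bridge C6–O–O–C3 spans two carbons that are also joined through C5 and C4: removing the two oxygen atoms and joining C3 to C6 gives a cyclobutane C3–C4–C5–C6, and with a hydroxyl on C6 this is a cyclobutanol that a radical ring expansion with O2 can reopen into the dioxane. A cyclobutane fused to the lactone can only be cis, which secures the C3/C4 relationship, and the same four-membered ring is the [2+2] adduct of the C3=C4 bond of an enol lactone with a two-carbon ketene equivalent.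

## Retrosynthesis

**C13=C14.** The diene of 20 is cut at C13=C14 into aldehyde 17 and diethyl cinnamylphosphonate 18. A cut at C14–C15 would need a vinyl metal or vinyl halide on the peroxide fragment and a palladium coupling, and a cut at C15=C16 would leave a dienal on the peroxide. The chosen cut imports C15=C16 with its geometry fixed and leaves one E-selective olefination. Aldehyde 17 has no diene and tolerates every earlier operation. The forward step needs carbonyl addition of the anion 19 to be faster than proton removal at C2.

**C13 oxidation level and C8=C9.** Aldehyde 17 comes from primary alcohol 16, and 16 from alkene 15 by diimide reduction. Alkene 15 is cut at C8=C9 into allyl dioxane 13 and hex-5-en-1-ol 14. Peroxycarbenium ions are trapped reliably only by allyl- and enol-silanes, so a three-carbon handle followed by cross-metathesis is the short way to C7–C13; a one-step introduction of the whole chain at C6 has no reliable counterpart. Compound 13 already holds all three stereocentres in an eleven-carbon core. The forward steps need a metathesis catalyst and a reductant that leave the O–O bond alone; the geometry of C8=C9 does not matter.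

**C6–C7.** Compound 13 is cut at C6–C7 into peroxyhemiketal 10 and allyltrimethylsilane 11, through peroxycarbenium ion 12. Both anomers of 10 converge on 12, so C6 is set only at this point and under the control of C4 in a rigid bicycle. Setting C6 before ring formation would mean acyclic control of a quaternary carbon. Compound 10 has eight carbons and its C6 configuration is irrelevant. The forward step needs ionisation of a tertiary peroxyhemiketal without O–O heterolysis, and attack anti to the C4 methyl.

**C3–O and C6–O (key cut).** Compound 10 is traced to cyclobutanol 7 and dioxygen 8 by removing O2 and joining C3 to C6. The usual routes to a 1,2-dioxane (hydroperoxide displacement, hydroperoxide oxa-Michael addition, singlet-oxygen cycloaddition) need a stereodefined leaving group at C3 or face control in an open chain. Here both C–O bonds come from O2 in one operation, the precursor is a robust peroxide-free bicycle, and the C3 configuration follows from the fact that only a cis closure is easy. The forward step needs β-scission toward C3, O2 capture at C3 and closure of hydroperoxy ketone 9 onto the unveiled C6 ketone.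

**C6–CH3.** Cyclobutanol 7 comes from cyclobutanone 6 by removing the C6 methyl. The methyl is placed here and the chain later because the nucleophile added to 12 should enter anti to the C4 methyl, which is the face the chain occupies in 20. Either carbinol epimer of 7 serves. The forward step needs a methyl donor that neither enolises the β-acyloxy ketone nor attacks the lactone.

**C3–C6 and C4–C5.** Cyclobutanone 6 is cut across the four-membered ring into α-angelica lactone 3 and keteniminium salt 4, with iminium salt 5 as the hydrolysed intermediate. The polarity matches: the nucleophilic β-carbon of the enol lactone (C3) meets the electrophilic carbon of 4 (C6). Lactone 3 supplies C1–C4 with the lactone and the C4 methyl; salt 4 supplies C5 and C6. A butenolide photocycloaddition would fuse the cyclobutane at C2–C3, and an achiral ketene would give a racemate; the chiral keteniminium sets the absolute configuration of C4. The C3–C6 bond made here is the one later given up to O2, so it serves as a temporary carbon tether. The forward step needs the enol lactone to react as a nucleophile without isomerising, and face selection by the auxiliary.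

**Amide.** Salt 4 is generated from amide 2, the N-acetyl derivative of the C2-symmetric amine 1; hydrolysis of 5 returns 1.

## Roads not taken

**Alternative 1:** A desymmetrising Baeyer–Villiger oxidation of 4-hydroxy-4-methylcyclohexanone A2.
- **Cut:** the lactone C1–O bond and the C4 stereocentre.
- **Key step:** cyclohexanone monooxygenase with O2, or a chiral Sc(OTf)3–N,N'-dioxide complex with H2O2, inserts oxygen next to one enantiotopic α-carbon. The tertiary hydroxyl then translactonises to give the hydroxyethyl γ-lactone A1.
- **Merits:** a cheap achiral substrate and catalytic enantiocontrol of C4 with a predictable sense. In this respect it is better than the chosen plan, which uses a stoichiometric (recoverable) auxiliary whose induction on this alkene is not established.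
- **Weak points:** A1 contains neither the peroxide nor C3 oxygenation nor C6. These would need chain extension at the hydroxyethyl end, dehydrogenation to a butenolide, a tertiary hydroperoxide at C6 and an oxa-Michael closure. That is a long sequence in which C6 is formed in an open chain with no control from C4.
- **Comparison:** the chosen plan sets against the better enantiocontrol a key step that builds the dioxane and fixes the C3/C4 relationship at once, and a C6 centre set on a rigid ring.

**Alternative 2:** A peroxy-Prins annulation ended by carboxylate capture.
- **Cut:** C6–O, C5–C6 and the lactone C4–O bond, leading to (R)-3-hydroperoxy-4-methylpent-4-enoic acid A4 and the ketone dimethyl ketal A5.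
- **Key step:** Me3SiOTf would exchange a methoxy group of A5 for the hydroperoxide and ionise to a peroxycarbenium ion. The alkene terminus C5 attacks it and the carboxyl traps the tertiary C4 cation, giving the silyl-protected bicycle A3.
- **Merits:** it is the most convergent of the four plans. Both rings, two stereocentres and most of the chain arrive in one step, and in step count it beats the chosen route.
- **Weak points:** the C6 centre arises from a cation whose two substituents (methyl and a primary alkyl chain) differ little, so little facial preference is expected. A4 is a secondary allylic hydroperoxide that must be enantiopure, and the obvious ene reaction gives it racemic. Allylic hydroperoxides are prone to Hock cleavage under Lewis acid, and the tertiary cation may lose a proton.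
- **Comparison:** the chosen plan is longer but sets C6 with a small nucleophile on a conformationally defined cation, and carries no free hydroperoxide through a Lewis acid step except the tertiary hemiketal.

**Alternative 3:** A late γ-C–H lactonisation of the dioxane acetic acid A7.
- **Cut:** the lactone C4–O bond; the C4 methyl stereocentre of A7 would come from citronellal.
- **Key step:** Mn(OTf)2 (divalent manganese) with a bis(pyridylmethyl)diamine ligand and H2O2 would oxidise the tertiary C4–H, and the bound carboxylate closes the lactone with retention, giving the acetate A6.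
- **Merits:** carboxylate-directed γ-lactonisation of unactivated tertiary C–H bonds is an established reaction type, and the chiral-pool origin makes the absolute configuration secure. That is an advantage over the auxiliary of the chosen plan.
- **Weak points:** the C4–H bond is deactivated by the adjacent C3–O bond, while the C3–H bond α to oxygen is activated. The O–O bond has to survive a manganese/H2O2 system. Because the C–H oxidation is stereoretentive, A7 must already have C3, C4 and C6 in the correct relative configuration, which moves the stereochemical problem to dioxane formation on an open chain.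
- **Comparison:** the chosen plan obtains the cis fusion by construction from a cyclobutane and never exposes the finished peroxide to an oxidising metal–peroxide system.

Key step: step 4

Assumption: the enantiomer of amide 2 that delivers the (1R,5R) ketone 6 can be chosen by trial on this enol lactone; both enantiomers of the amine are equally available.

## Route

Step 1
Reactants: 1 trans-2,5-dimethylpyrrolidine (one enantiomer)
Product: 2 1-(trans-2,5-dimethylpyrrolidin-1-yl)ethan-1-one
Conditions: Ac2O, Et3N, DMAP (cat.), CH2Cl2, 0 °C → rt
Reagents that add atoms: acetic anhydride, CC(=O)OC(C)=O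
Why: N-Acylation of a hindered secondary amine with an anhydride; the stereocentres of 1 are not involved.

Step 2
Reactants: 2 1-(trans-2,5-dimethylpyrrolidin-1-yl)ethan-1-one, of the handedness that delivers (1R,5R)-6; 3 α-angelica lactone (5-methylfuran-2(3H)-one)
Product: 6 (1R,5R)-1-methyl-2-oxabicyclo[3.2.0]heptane-3,6-dione, via keteniminium triflate 4 (not isolated), via cyclobutaniminium triflate 5 (not isolated)
Conditions: Tf2O, 2,4,6-collidine, 3 (2 equiv), ClCH2CH2Cl, −20 °C → 60 °C; then H2O, 40 °C
Reagents that add atoms: water, O
Why: Keteniminium–alkene [2+2] cycloaddition followed by iminium hydrolysis: the electrophilic central carbon of 4 bonds to the nucleophilic β-carbon of the enol lactone (future C3) and the enamine carbon closes on the oxygen-stabilised cationic carbon (future C4), which places the ketone next to the ring-fusion CH. The cis fusion is enforced by the four-membered ring, and the absolute configuration of C3 and C4 is set together by the C2-symmetric pyrrolidine, whose flanking methyl groups leave one approach of the flat lactone to 4 open. Hydrolysis of 5 with water alone keeps the β-acyloxy ketone away from base.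

Step 3
Reactants: 6 (1R,5R)-1-methyl-2-oxabicyclo[3.2.0]heptane-3,6-dione
Product: 7 (1R,5S,6RS)-6-hydroxy-1,6-dimethyl-2-oxabicyclo[3.2.0]heptan-3-one (cis-fused; either carbinol epimer)
Conditions: MeTi(OiPr)3, THF, −30 °C → 0 °C; aq. NH4Cl
Reagents that add atoms: methyltitanium triisopropoxide, C[Ti](OC(C)C)(OC(C)C)OC(C)C
Why: Chemoselective 1,2-addition of a non-basic methyltitanium reagent to the strained ketone; the lactone is not attacked and the β-acyloxy ketone is not enolised. The carbinol centre forms as an epimer mixture that needs no separation because step 4 destroys it. A non-saponifying work-up is used because the epimer with OH cis to the lactone ring is the lactone of a meso dihydroxy acid and would racemise if the lactone were opened and reclosed.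

Step 4
Reactants: 7 (1R,5S,6RS)-6-hydroxy-1,6-dimethyl-2-oxabicyclo[3.2.0]heptan-3-one; 8 dioxygen
Product: 10 (4aR,7aR)-3-hydroxy-3,4a-dimethyltetrahydro-3H-furo[3,2-c][1,2]dioxin-6(4H)-one (cis-fused; both anomers at the hemiketal carbon), via hydroperoxy ketone 9 (not isolated)
Conditions: Co(acac)2 (10 mol %), O2 (1 atm), CH2Cl2, rt
Reagents that add atoms: none
Why: This is the cobalt-catalysed aerobic ring expansion of a cyclobutanol to a 1,2-dioxan-3-ol, the four-membered counterpart of the cyclopropanol to 1,2-dioxolan-3-ol oxidation. Co(acac)2 (divalent cobalt) is oxidised by O2 to a trivalent cobalt species that binds 7 as its alkoxide; homolysis gives the C6 alkoxy radical, whose strain-driven β-scission breaks C3–C6 and leaves a methyl ketone at C6 and a secondary radical at C3. The C3 radical captures 8 and the peroxyl radical is taken through a cobalt peroxide to hydroperoxide 9, which forms the C3–O bond and passes the chain on. The dioxane then closes by 6-exo-trig addition of the hydroperoxide oxygen to the ketone carbonyl (C6–O bond), a reversible peroxyhemiketalisation. C4 is a spectator and keeps its configuration; C3 becomes planar at the radical stage and is set anew under control of the quaternary C4, since only O2 capture cis to the acetonyl arm can close to the unstrained cis-fused bicycle, so ring closure selects the required C3 configuration and uncyclised material is removed by chromatography. C6 forms as an anomer mixture under thermodynamic control, which is harmless because step 5 passes through a planar cation. The selectivity the step needs is β-scission toward C3 and not toward C5 or the methyl group; it is secured because cleavage toward C3 gives a secondary radical, the alternatives give a primary radical or methyl, and both ring bonds release the same strain.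

Step 5
Reactants: 10 (4aR,7aR)-3-hydroxy-3,4a-dimethyltetrahydro-3H-furo[3,2-c][1,2]dioxin-6(4H)-one; 11 allyltrimethylsilane
Product: 13 (3S,4aR,7aR)-3,4a-dimethyl-3-(prop-2-en-1-yl)tetrahydro-3H-furo[3,2-c][1,2]dioxin-6(4H)-one, via peroxycarbenium ion 12 (not isolated)
Conditions: SnCl4, 11 (5 equiv), CH2Cl2, −78 °C → −40 °C
Reagents that add atoms: none
Why: Hosomi–Sakurai-type allylation of a peroxycarbenium ion: SnCl4 ionises either anomer of the tertiary peroxyhemiketal to the same planar cation 12, so the step is stereoconvergent. Cation 12 should react through the half-chair with the C4 methyl pseudoequatorial, and chair-like axial attack on the face anti to the C4 methyl puts the allyl group cis to the lactone oxygen and the C6 methyl cis to the C4 methyl, which is the (S) configuration of C6 in 20. Low temperature and a neutral π-nucleophile leave the O–O bond and the lactone intact.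

Step 6
Reactants: 13 (3S,4aR,7aR)-3,4a-dimethyl-3-(prop-2-en-1-yl)tetrahydro-3H-furo[3,2-c][1,2]dioxin-6(4H)-one; 14 hex-5-en-1-ol
Product: 15 (3S,4aR,7aR)-3-(7-hydroxyhept-2-en-1-yl)-3,4a-dimethyltetrahydro-3H-furo[3,2-c][1,2]dioxin-6(4H)-one (E/Z mixture)
Conditions: second-generation Hoveyda–Grubbs catalyst [(H2IMes)Cl2Ru=CH(2-iPrOC6H4)] (5 mol %), 14 (4 equiv), CH2Cl2, 40 °C
Reagents that add atoms: none
Why: Olefin cross-metathesis of two unhindered terminal alkenes, driven by loss of ethene and an excess of 14; the phosphine-free ruthenium carbene tolerates the dialkyl peroxide, the free alcohol and the lactone. The geometry of the new C8=C9 bond is irrelevant because step 7 saturates it.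

Step 7
Reactants: 15 (3S,4aR,7aR)-3-(7-hydroxyhept-2-en-1-yl)-3,4a-dimethyltetrahydro-3H-furo[3,2-c][1,2]dioxin-6(4H)-one
Product: 16 (3S,4aR,7aR)-3-(7-hydroxyheptyl)-3,4a-dimethyltetrahydro-3H-furo[3,2-c][1,2]dioxin-6(4H)-one
Conditions: KO2CN=NCO2K, AcOH, CH2Cl2/MeOH, 0 °C → rt (repeated charges)
Reagents that add atoms: none
Why: Diimide reduction: H2 is transferred to the C=C bond through a concerted cyclic transition state and O–O bonds are not reduced, in contrast to catalytic hydrogenation. Generating diimide from the azodicarboxylate salt with acetic acid keeps the medium weakly acidic, which protects the β-peroxy lactone from base.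

Step 8
Reactants: 16 (3S,4aR,7aR)-3-(7-hydroxyheptyl)-3,4a-dimethyltetrahydro-3H-furo[3,2-c][1,2]dioxin-6(4H)-one
Product: 17 7-[(3S,4aR,7aR)-3,4a-dimethyl-6-oxotetrahydro-3H-furo[3,2-c][1,2]dioxin-3-yl]heptanal
Conditions: Dess–Martin periodinane, CH2Cl2, 0 °C → rt
Reagents that add atoms: none
Why: Dess–Martin oxidation of a primary alcohol to the aldehyde under non-basic, non-reducing conditions that the peroxide tolerates; no over-oxidation is expected.

Step 9
Reactants: 17 7-[(3S,4aR,7aR)-3,4a-dimethyl-6-oxotetrahydro-3H-furo[3,2-c][1,2]dioxin-3-yl]heptanal; 18 diethyl [(2E)-3-phenylprop-2-en-1-yl]phosphonate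
Product: 20 plakortolide Q [(3S,4aR,7aR)-3,4a-dimethyl-3-[(7E,9E)-10-phenyldeca-7,9-dien-1-yl]tetrahydro-3H-furo[3,2-c][1,2]dioxin-6(4H)-one], via lithiated phosphonate 19 (not isolated)
Conditions: 18, LiN(SiMe3)2 (slight deficit relative to 18), THF, −78 °C; then 17, −78 °C → 0 °C
Reagents that add atoms: none
Why: Horner–Wadsworth–Emmons olefination with an allylic phosphonate anion, which should give the new C13=C14 bond mainly as the E isomer, while the C15=C16 geometry is carried in from 18. The anion 19 is pre-formed with a slight deficit of base and meets the aldehyde at −78 °C, so that carbonyl addition outruns enolisation of the lactone and E1cB opening of the peroxide.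

## Compound list

1 | trans-2,5-dimethylpyrrolidine (one enantiomer; pyrrolidine stereocentres left unspecified in the SMILES of 1, 2, 4 and 5) | CC1CCC(C)N1 | starting material
2 | 1-(trans-2,5-dimethylpyrrolidin-1-yl)ethan-1-one | CC(=O)N1C(C)CCC1C | intermediate
3 | α-angelica lactone (5-methylfuran-2(3H)-one) | CC1=CCC(=O)O1 | starting material
4 | trans-1-ethenylidene-2,5-dimethylpyrrolidin-1-ium trifluoromethanesulfonate (keteniminium triflate) | C=C=[N+]1C(C)CCC1C.[O-]S(=O)(=O)C(F)(F)F | intermediate
5 | trans-2,5-dimethyl-1-[(1R,5S)-1-methyl-3-oxo-2-oxabicyclo[3.2.0]heptan-6-ylidene]pyrrolidin-1-ium trifluoromethanesulfonate (cyclobutaniminium triflate) | CC3CCC(C)[N+]3=C1C[C@@]2(C)OC(=O)C[C@H]21.[O-]S(=O)(=O)C(F)(F)F | intermediate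
6 | (1R,5R)-1-methyl-2-oxabicyclo[3.2.0]heptane-3,6-dione | O=C1C[C@@]2(C)OC(=O)C[C@H]21 | intermediate
7 | (1R,5S,6RS)-6-hydroxy-1,6-dimethyl-2-oxabicyclo[3.2.0]heptan-3-one | CC1(O)C[C@@]2(C)OC(=O)C[C@H]21 | intermediate
8 | dioxygen | O=O | starting material
9 | (4R,5R)-4-hydroperoxy-5-methyl-5-(2-oxopropyl)oxolan-2-one | CC(=O)C[C@@]1(C)OC(=O)C[C@H]1OO | intermediate
10 | (4aR,7aR)-3-hydroxy-3,4a-dimethyltetrahydro-3H-furo[3,2-c][1,2]dioxin-6(4H)-one (both anomers) | CC1(O)C[C@@]2(C)OC(=O)C[C@H]2OO1 | intermediate
11 | allyltrimethylsilane | C=CC[Si](C)(C)C | starting material
12 | (4aR,7aR) peroxycarbenium ion formed from 10 by loss of hydroxide from the hemiketal carbon | CC1C[C@@]2(C)OC(=O)C[C@H]2O[O+]=1 | intermediate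
13 | (3S,4aR,7aR)-3,4a-dimethyl-3-(prop-2-en-1-yl)tetrahydro-3H-furo[3,2-c][1,2]dioxin-6(4H)-one | C[C@]1(CC=C)C[C@@]2(C)OC(=O)C[C@H]2OO1 | intermediate
14 | hex-5-en-1-ol | C=CCCCCO | starting material
15 | (3S,4aR,7aR)-3-(7-hydroxyhept-2-en-1-yl)-3,4a-dimethyltetrahydro-3H-furo[3,2-c][1,2]dioxin-6(4H)-one (E/Z mixture) | C[C@]1(CC=CCCCCO)C[C@@]2(C)OC(=O)C[C@H]2OO1 | intermediate
16 | (3S,4aR,7aR)-3-(7-hydroxyheptyl)-3,4a-dimethyltetrahydro-3H-furo[3,2-c][1,2]dioxin-6(4H)-one | C[C@]1(CCCCCCCO)C[C@@]2(C)OC(=O)C[C@H]2OO1 | intermediate
17 | 7-[(3S,4aR,7aR)-3,4a-dimethyl-6-oxotetrahydro-3H-furo[3,2-c][1,2]dioxin-3-yl]heptanal | C[C@]1(CCCCCCC=O)C[C@@]2(C)OC(=O)C[C@H]2OO1 | intermediate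
18 | diethyl [(2E)-3-phenylprop-2-en-1-yl]phosphonate | CCOP(=O)(OCC)C/C=C/c1ccccc1 | starting material
19 | lithium salt of the α-carbanion of 18 | [Li+].CCOP(=O)(OCC)[CH-]/C=C/c1ccccc1 | intermediate
20 | plakortolide Q, (3S,4aR,7aR)-3,4a-dimethyl-3-[(7E,9E)-10-phenyldeca-7,9-dien-1-yl]tetrahydro-3H-furo[3,2-c][1,2]dioxin-6(4H)-one | C[C@]1(CCCCCC/C=C/C=C/c2ccccc2)C[C@@]2(C)OC(=O)C[C@H]2OO1 | target

## Step count and risks

Total: 9 steps. Longest linear sequence: 9 steps (1 → 20; 8 steps from 3). The chain pieces 11, 14 and 18 are commercial.

**Step 4 (key step).**
- What may go wrong: unselective capture of O2 at the planar C3 radical. Methyl and acetonyl on C4 differ little in size, so part of the material may be oxygenated on the face that cannot cyclise. Cleavage toward C5 and slow turnover of the cobalt alkoxide are further concerns, since a cyclobutanol is a less willing substrate than a cyclopropanol.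
- Fallback, from 7, returning at 10: hypoiodite alkoxy-radical fragmentation of 7 (PhI(OAc)2, I2, visible light) should perform the same β-scission but trap the C3 radical with iodine, giving (5R)-4-iodo-5-methyl-5-(2-oxopropyl)oxolan-2-one F1, whose C3 configuration no longer matters. Et3N eliminates HI to the butenolide (R)-5-methyl-5-(2-oxopropyl)furan-2(5H)-one F2. H2O2 (urea adduct) with catalytic Et2NH in CF3CH2OH then adds to the ketone to give the perhydrate (5R)-5-(2-hydroperoxy-2-hydroxypropyl)-5-methylfuran-2(5H)-one F3. Its hydroperoxide closes by intramolecular oxa-Michael addition to C3 from the face of its own tether, which gives 10 with the cis fusion. The same H2O2/amine treatment would also return uncyclised hydroperoxide from the cobalt reaction to 10, because it eliminates to F2 under these conditions.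

**Step 2.**
- What may go wrong: acid-promoted isomerisation or oligomerisation of the enol lactone may compete with cycloaddition, since an enol ester is a weaker nucleophile than an enol ether. Face discrimination by the auxiliary may also be modest for this small, flat alkene.
- Fallback, from 3, returning at 6: dichloroketene [2+2] cycloaddition (Cl3CCOCl, Zn(Cu), Et2O), which has the same regiochemistry, should give racemic cis-7,7-dichloro-1-methyl-2-oxabicyclo[3.2.0]heptane-3,6-dione F4. Reductive dechlorination (Zn, AcOH) gives racemic cis-1-methyl-2-oxabicyclo[3.2.0]heptane-3,6-dione F5, and the antipodes are separated by preparative chromatography on a chiral stationary phase to give 6.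

**Step 5.**
- What may go wrong: slow ionisation of the tertiary hydroxyl, so that the ring-opened hydroperoxy ketone form is attacked by SnCl4 and undergoes Hock-type O–O heterolysis instead of C–C bond formation.
- Fallback, from 10, returning at 13: acetal exchange (MeOH, HC(OMe)3, cat. TsOH) should give the methyl peroxyketal (4aR,7aR)-3-methoxy-3,4a-dimethyltetrahydro-3H-furo[3,2-c][1,2]dioxin-6(4H)-one F6, which cannot ring-open. TiCl4 or Me3SiOTf at −78 °C in the presence of 11 then generates 12 and gives 13.

**Step 9.**
- What may go wrong: proton transfer from C2 of the lactone to the phosphonate anion, followed by E1cB opening of the dioxane, in competition with addition to the aldehyde.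
- Fallback, from 17, returning at 20: Wittig olefination with the much less basic ylide from cinnamyltriphenylphosphonium bromide (NaN(SiMe3)2, consumed before 17 is added) should give the diene as a mixture at C13=C14 containing (3S,4aR,7aR)-3,4a-dimethyl-3-[(7Z,9E)-10-phenyldeca-7,9-dien-1-yl]tetrahydro-3H-furo[3,2-c][1,2]dioxin-6(4H)-one F7. Iodine-catalysed photoisomerisation (I2 cat., daylight, hexane) then equilibrates the mixture to the (E,E) diene 20.

## Further compounds

F1 | step 4 | (5R)-4-iodo-5-methyl-5-(2-oxopropyl)oxolan-2-one (C4 epimers) | CC(=O)C[C@@]1(C)OC(=O)CC1I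
F2 | step 4 | (R)-5-methyl-5-(2-oxopropyl)furan-2(5H)-one | CC(=O)C[C@@]1(C)OC(=O)C=C1
F3 | step 4 | (5R)-5-(2-hydroperoxy-2-hydroxypropyl)-5-methylfuran-2(5H)-one | CC(O)(OO)C[C@@]1(C)OC(=O)C=C1
F4 | step 2 | racemic cis-7,7-dichloro-1-methyl-2-oxabicyclo[3.2.0]heptane-3,6-dione | O=C1C(Cl)(Cl)[C@@]2(C)OC(=O)C[C@H]21.O=C1C(Cl)(Cl)[C@]2(C)OC(=O)C[C@@H]21
F5 | step 2 | racemic cis-1-methyl-2-oxabicyclo[3.2.0]heptane-3,6-dione | O=C1C[C@@]2(C)OC(=O)C[C@H]21.O=C1C[C@]2(C)OC(=O)C[C@@H]21
F6 | step 5 | (4aR,7aR)-3-methoxy-3,4a-dimethyltetrahydro-3H-furo[3,2-c][1,2]dioxin-6(4H)-one (both anomers) | COC1(C)C[C@@]2(C)OC(=O)C[C@H]2OO1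
F7 | step 9 | (3S,4aR,7aR)-3,4a-dimethyl-3-[(7Z,9E)-10-phenyldeca-7,9-dien-1-yl]tetrahydro-3H-furo[3,2-c][1,2]dioxin-6(4H)-one | C[C@]1(CCCCCC/C=C\C=C\c2ccccc2)C[C@@]2(C)OC(=O)C[C@H]2OO1
A1 | alternative 1 | (S)-5-(2-hydroxyethyl)-5-methyloxolan-2-one | OCC[C@@]1(C)OC(=O)CC1
A2 | alternative 1 | 4-hydroxy-4-methylcyclohexan-1-one | CC1(O)CCC(=O)CC1
A3 | alternative 2 | (3S,4aR,7aR)-3-{7-[tert-butyl(diphenyl)silyl]oxyheptyl}-3,4a-dimethyltetrahydro-3H-furo[3,2-c][1,2]dioxin-6(4H)-one | C[C@]1(CCCCCCCO[Si](c3ccccc3)(c4ccccc4)C(C)(C)C)C[C@@]2(C)OC(=O)C[C@H]2OO1
A4 | alternative 2 | (R)-3-hydroperoxy-4-methylpent-4-enoic acid | OC(=O)C[C@H](C(C)=C)OO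
A5 | alternative 2 | 9-{[tert-butyl(diphenyl)silyl]oxy}-2,2-dimethoxynonane | COC(C)(OC)CCCCCCCO[Si](c1ccccc1)(c1ccccc1)C(C)(C)C
A6 | alternative 3 | 7-[(3S,4aR,7aR)-3,4a-dimethyl-6-oxotetrahydro-3H-furo[3,2-c][1,2]dioxin-3-yl]heptyl acetate | C[C@]1(CCCCCCCOC(C)=O)C[C@@]2(C)OC(=O)C[C@H]2OO1
A7 | alternative 3 | 2-[(3R,4S,6S)-6-(7-acetoxyheptyl)-4,6-dimethyl-1,2-dioxan-3-yl]acetic acid | C[C@]1(CCCCCCCOC(C)=O)C[C@H](C)[C@@H](CC(=O)O)OO1
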